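**Plan**

Ring numbering used below: C1 = alkylidene carbon, C2 = CH bearing the hydroxypropyl chain, C3 = quaternary carbon, C4 = carbinol carbon, C5 and C6 = the two ring CH2.
Cuts: (a) the sp3–sp2 bond between the second side-chain carbon on C3 and the (E)-trisubstituted alkene (B-alkyl Suzuki–Miyaura; ring half plus an epoxy alkenyl iodide from nerol); (b) the ring C5–C6 bond; (c) the methyl–C4 bond (methyl addition to a C4 ketone); (d) the ring C2–C3 bond (Ireland–Claisen).
Enabling feature: with C4 as a ketone, C5 is its α-carbon and C6 is the γ-carbon of the exocyclic C1=C(CH3)–C=O unit. The C5–C6 bond therefore joins a ketone-enolate carbon to a dienolate γ-carbon (a 1,6-dicarbonyl relationship) and can be closed by oxidising the bis-enolate of a precursor in which both carbons are plain methyl groups.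
Forward order: Ireland–Claisen (C2, C3) → enol lactone → β-ketoester → (E)-enol tosylate → methyl coupling (fixes the alkene) → oxidative closure of the six-membered ring → methyl addition at C4 → Suzuki union with the epoxide half → ester reduction, desilylation, allylic oxidation.
Stereochemistry: C2/C3 from the chair transition state of a reagent-controlled Ireland–Claisen on a (Z)-enyne ester; C4 from equatorial attack on the ring ketone (C2 chain axial); the exocyclic (Z)-alkene from stereoretentive coupling of a geometrically defined enol tosylate; the (E)-chain alkene from syn-borylcupration/methylation; the epoxide from Sharpless epoxidation of nerol.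

Key step: step 7

Assumption: the (S,S)-enantiomer of the bromoborane controller is written for step 2; if it induces the opposite absolute sense, its (R,R)-enantiomer is used and nothing else changes.

**Route**

Step 1
Reactants: 1 5-[(tert-butyldimethylsilyl)oxy]pentanoic acid; 2 (2Z)-3-methylpent-2-en-4-yn-1-ol
Product: 3 (2Z)-3-methylpent-2-en-4-yn-1-yl 5-[(tert-butyldimethylsilyl)oxy]pentanoate
Conditions: DCC, DMAP (cat.), CH2Cl2, 0 °C → rt
Reagents that add atoms: none
Why: Steglich esterification of a primary allylic alcohol under neutral conditions, which should leave the (Z)-enyne geometry and the silyl ether untouched.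

Step 2
Reactants: 3 (2Z)-3-methylpent-2-en-4-yn-1-yl 5-[(tert-butyldimethylsilyl)oxy]pentanoate
Product: 5 (2S,3S)-2-{3-[(tert-butyldimethylsilyl)oxy]propyl}-3-ethynyl-3-methylpent-4-enoic acid, via boron ketene acetal 4 (not isolated)
Conditions: (S,S)-2-bromo-4,5-diphenyl-1,3-bis{[3,5-bis(trifluoromethyl)phenyl]sulfonyl}-1,3,2-diazaborolidine (preformed, 1.2 equiv), i-Pr2NEt, CH2Cl2, −78 °C, then −20 °C → rt; aqueous workup
Reagents that add atoms: none
Why: Enantioselective boron-mediated Ireland–Claisen rearrangement, in which soft enolisation should give ketene acetal 4 with the alkyl chain cis to O–B, the chair [3,3] shift then places this chain and the methyl of the (Z)-enyne pseudo-equatorial (ethynyl pseudo-axial) and so fixes the relative configuration of the new tertiary C2 and quaternary C3, while the C2-symmetric diazaborolidine selects the enolate face and hence the absolute configuration.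

Step 3
Reactants: 5 (2S,3S)-2-{3-[(tert-butyldimethylsilyl)oxy]propyl}-3-ethynyl-3-methylpent-4-enoic acid
Product: 6 (3S,4S)-3-{3-[(tert-butyldimethylsilyl)oxy]propyl}-4-ethenyl-4-methyl-5-methylideneoxolan-2-one
Conditions: AuCl (5 mol %), K2CO3 (10 mol %), MeCN, rt
Reagents that add atoms: none
Why: Gold-catalysed 5-exo-dig cycloisomerisation of a γ-alkynoic acid (carboxylate attack on the internal alkyne carbon, then protodeauration), giving an enol lactone that activates the acid carbon as an enol ester and masks the methyl ketone, with both stereocentres untouched.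

Step 4
Reactants: 6 (3S,4S)-3-{3-[(tert-butyldimethylsilyl)oxy]propyl}-4-ethenyl-4-methyl-5-methylideneoxolan-2-one
Product: 7 methyl (4S,5S)-4-{3-[(tert-butyldimethylsilyl)oxy]propyl}-5-ethenyl-2,5-dimethyl-3,6-dioxoheptanoate (both C2 epimers)
Conditions: methyl propionate, LiN(i-Pr)2, THF, −78 °C; then 6, −78 → −40 °C; AcOH
Reagents that add atoms: methyl propionate, CCC(=O)OC
Why: Crossed Claisen acylation with the enol ester as acyl donor, in which the tetrahedral adduct should expel the ketone enolate (unmasking the acetyl group) and the β-ketoester is held as its enolate until the quench, so that the adjacent C4 stereocentre is not epimerised and the new C2 centre, removed in step 5, does not matter.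

Step 5
Reactants: 7 methyl (4S,5S)-4-{3-[(tert-butyldimethylsilyl)oxy]propyl}-5-ethenyl-2,5-dimethyl-3,6-dioxoheptanoate
Product: 8 methyl (2E,4S,5S)-4-{3-[(tert-butyldimethylsilyl)oxy]propyl}-5-ethenyl-2,5-dimethyl-3-{[(4-methylphenyl)sulfonyl]oxy}-6-oxohept-2-enoate
Conditions: TsCl, N-methylimidazole, Et3N, toluene, 0 °C
Reagents that add atoms: 4-methylbenzenesulfonyl chloride, Cc1ccc(cc1)S(=O)(=O)Cl
Why: Stereocomplementary enol tosylation of an α-substituted β-ketoester, in which the non-chelating amine conditions should tosylate the enolate with the enol oxygen trans to the ester and give the (E)-tosylate (OTs cis to the 2-methyl), the simple ketone being left alone.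

Step 6
Reactants: 8 methyl (2E,4S,5S)-4-{3-[(tert-butyldimethylsilyl)oxy]propyl}-5-ethenyl-2,5-dimethyl-3-{[(4-methylphenyl)sulfonyl]oxy}-6-oxohept-2-enoate
Product: 9 methyl (2Z,4R,5S)-4-{3-[(tert-butyldimethylsilyl)oxy]propyl}-5-ethenyl-2,3,5-trimethyl-6-oxohept-2-enoate
Conditions: MeZnCl, Pd(dppf)Cl2 (5 mol %), THF, 50 °C
Reagents that add atoms: methylzinc chloride, C[Zn]Cl
Why: Negishi coupling of an enol tosylate, which proceeds with retention at the sp2 carbon and should place the new 3-methyl (the future ring C6) cis to the 2-methyl and trans to the ester, the methyl ketone being inert to the organozinc reagent.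

Step 7
Reactants: 9 methyl (2Z,4R,5S)-4-{3-[(tert-butyldimethylsilyl)oxy]propyl}-5-ethenyl-2,3,5-trimethyl-6-oxohept-2-enoate
Product: 11 methyl (2Z)-2-[(2R,3S)-2-{3-[(tert-butyldimethylsilyl)oxy]propyl}-3-ethenyl-3-methyl-4-oxocyclohexylidene]propanoate, via dilithium bis-enolate 10 (not isolated)
Conditions: LiN(i-Pr)2 (2.3 equiv), THF–DMPU, −78 °C; then Fe(acac)3 (2.2 equiv), −78 → 0 °C, high dilution
Reagents that add atoms: none
Why: Proposed new method: two equivalents of LDA should remove one proton from the acetyl methyl (the only enolisable side of that ketone, its other α-carbon being quaternary) and one from the 3-methyl of the enoate (γ-deprotonation to the ester dienolate; the other γ-hydrogen, on C4, lies in the alkene plane because of allylic 1,3-strain with the ester and is not removed), and one-electron oxidation of bis-enolate 10 by trivalent iron should give an α-keto radical that bonds to the terminal CH2 of the dienolate, a second electron transfer restoring the conjugated enoate. The closest known reaction types are the intramolecular oxidative heterocoupling of two enolates by iron or copper salts and the oxidative γ,γ-dimerisation of ester dienolates; coupling of a ketone enolate with the γ-carbon of a dienolate within one molecule has not been shown. The cyclohexanone ring closes in a 6-endo-trig mode (attack on the dienolate terminus, the internal dienolate carbon staying in the ring), the mode favoured by α-keto radicals whose carbonyl lies inside the forming ring and by 1,1-disubstituted alkene termini. No stereocentre is formed, the two existing ones lose no hydrogen, and the alkene geometry should be kept because at −78 °C the central bond of the dienolate and of the delocalised ester radical retains double-bond character in the arrangement inherited from 9. The step needs γ- over α-coupling at the dienolate and ring closure over dimerisation: the α-carbon is fully substituted and α-coupling would give a non-conjugated product with a new quaternary centre, and the two enolate carbons are held six atoms apart in dilute solution.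

Step 8
Reactants: 11 methyl (2Z)-2-[(2R,3S)-2-{3-[(tert-butyldimethylsilyl)oxy]propyl}-3-ethenyl-3-methyl-4-oxocyclohexylidene]propanoate
Product: 12 methyl (2Z)-2-[(2R,3S,4S)-2-{3-[(tert-butyldimethylsilyl)oxy]propyl}-3-ethenyl-4-hydroxy-3,4-dimethylcyclohexylidene]propanoate
Conditions: MeLi (1.2 equiv), Et2O–THF, −78 °C; then H2O
Reagents that add atoms: methyllithium, [Li]C
Why: 1,2-Addition of methyllithium to the ketone (far more electrophilic than the hindered tetrasubstituted enoate), in which allylic 1,3-strain with the ester holds the C2 chain axial so that axial attack at C4 suffers a 1,3-diaxial clash, the methyl should enter equatorially and the hydroxyl end axial, cis to the C2 chain (4S).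

Step 9
Reactants: 13 nerol, (2Z)-3,7-dimethylocta-2,6-dien-1-ol
Product: 14 [(2R,3S)-3-methyl-3-(4-methylpent-3-en-1-yl)oxiran-2-yl]methanol
Conditions: Ti(Oi-Pr)4 (cat.), D-(−)-diisopropyl tartrate (cat.), t-BuOOH, 4 Å molecular sieves, CH2Cl2, −20 °C
Reagents that add atoms: tert-butyl hydroperoxide, CC(C)(C)OO
Why: Sharpless asymmetric epoxidation of a (Z)-allylic alcohol, in which the D-(−)-tartrate should deliver oxygen to the face that gives the (2R,3S)-epoxide with the two chains cis, the remote trisubstituted alkene lacking the directing hydroxyl and staying intact.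

Step 10
Reactants: 14 [(2R,3S)-3-methyl-3-(4-methylpent-3-en-1-yl)oxiran-2-yl]methanol
Product: 15 [(2R,3S)-3-methyl-3-(4-methylpent-3-en-1-yl)oxiran-2-yl]methyl trifluoromethanesulfonate
Conditions: Tf2O, 2,6-lutidine, CH2Cl2, −78 °C; used at once
Reagents that add atoms: trifluoromethanesulfonic anhydride, FC(F)(F)S(=O)(=O)OS(=O)(=O)C(F)(F)F
Why: O-Sulfonylation of the primary alcohol at low temperature with a hindered base, which touches neither stereocentre nor the epoxide.

Step 11
Reactants: 15 [(2R,3S)-3-methyl-3-(4-methylpent-3-en-1-yl)oxiran-2-yl]methyl trifluoromethanesulfonate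
Product: 17 (2S,3R)-3-(but-3-yn-1-yl)-2-methyl-2-(4-methylpent-3-en-1-yl)oxirane, via silylalkyne 16 (not isolated)
Conditions: 1-(trimethylsilyl)propyne, n-BuLi, THF, −78 °C; then 15, THF–DMPU, −78 → −40 °C; then K2CO3 (cat.), MeOH, rt
Reagents that add atoms: 1-(trimethylsilyl)propyne, CC#C[Si](C)(C)C
Why: SN2 alkylation of lithiated 1-(trimethylsilyl)propyne, which reacts at its propargylic carbon, at the primary triflate (faster than epoxide opening at −78 °C), followed by basic methanolysis of the alkynyl C–Si bond, the stereocentres being untouched.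

Step 12
Reactants: 17 (2S,3R)-3-(but-3-yn-1-yl)-2-methyl-2-(4-methylpent-3-en-1-yl)oxirane
Product: 18 4,4,5,5-tetramethyl-2-{(1E)-2-methyl-4-[(2R,3S)-3-methyl-3-(4-methylpent-3-en-1-yl)oxiran-2-yl]but-1-en-1-yl}-1,3,2-dioxaborolane
Conditions: CuCl (10 mol %), Xantphos (10 mol %), NaOt-Bu, B2pin2, MeI, THF, rt
Reagents that add atoms: bis(pinacolato)diboron, CC1(C)OB(OC1(C)C)B1OC(C)(C)C(C)(C)O1; iodomethane, CI
Why: Copper-catalysed carboboration of a terminal alkyne, in which syn-borylcupration should put boron on the terminal carbon and copper on the internal one and the alkenylcopper is methylated with retention, giving the (E)-alkenylboronate with boron and methyl cis.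

Step 13
Reactants: 18 4,4,5,5-tetramethyl-2-{(1E)-2-methyl-4-[(2R,3S)-3-methyl-3-(4-methylpent-3-en-1-yl)oxiran-2-yl]but-1-en-1-yl}-1,3,2-dioxaborolane
Product: 19 (2S,3R)-3-[(3E)-4-iodo-3-methylbut-3-en-1-yl]-2-methyl-2-(4-methylpent-3-en-1-yl)oxirane
Conditions: NaOH (aq), then I2, THF, 0 °C
Reagents that add atoms: iodine, II
Why: Iododeboronation of an alkenylboronate through its hydroxide ate complex, which should replace boron by iodine with retention of the (E) geometry under conditions that the epoxide tolerates.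

Step 14
Reactants: 12 methyl (2Z)-2-[(2R,3S,4S)-2-{3-[(tert-butyldimethylsilyl)oxy]propyl}-3-ethenyl-4-hydroxy-3,4-dimethylcyclohexylidene]propanoate; 19 (2S,3R)-3-[(3E)-4-iodo-3-methylbut-3-en-1-yl]-2-methyl-2-(4-methylpent-3-en-1-yl)oxirane
Product: 21 methyl (2Z)-2-[(2R,3S,4S)-2-{3-[(tert-butyldimethylsilyl)oxy]propyl}-4-hydroxy-3,4-dimethyl-3-{(3E)-4-methyl-6-[(2R,3S)-3-methyl-3-(4-methylpent-3-en-1-yl)oxiran-2-yl]hex-3-en-1-yl}cyclohexylidene]propanoate, via alkylborane 20 (not isolated)
Conditions: 9-BBN dimer, THF, 60 °C; then 19, Pd(dppf)Cl2 (cat.), AsPh3 (cat.), Cs2CO3, DMF–H2O, rt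
Reagents that add atoms: none
Why: Anti-Markovnikov hydroboration of the only monosubstituted alkene with 9-BBN followed by B-alkyl Suzuki–Miyaura coupling with the alkenyl iodide, which should proceed with retention of the (E) geometry and tolerate the epoxide, the ester and the hindered tertiary alcohol.

Step 15
Reactants: 21 methyl (2Z)-2-[(2R,3S,4S)-2-{3-[(tert-butyldimethylsilyl)oxy]propyl}-4-hydroxy-3,4-dimethyl-3-{(3E)-4-methyl-6-[(2R,3S)-3-methyl-3-(4-methylpent-3-en-1-yl)oxiran-2-yl]hex-3-en-1-yl}cyclohexylidene]propanoate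
Product: 22 (2Z)-2-[(2R,3S,4S)-2-{3-[(tert-butyldimethylsilyl)oxy]propyl}-4-hydroxy-3,4-dimethyl-3-{(3E)-4-methyl-6-[(2R,3S)-3-methyl-3-(4-methylpent-3-en-1-yl)oxiran-2-yl]hex-3-en-1-yl}cyclohexylidene]propan-1-ol
Conditions: i-Bu2AlH (3.5 equiv), CH2Cl2, −78 °C; aqueous workup
Reagents that add atoms: none
Why: Reduction of the α,β-unsaturated ester to the allylic alcohol with diisobutylaluminium hydride at −78 °C, where the trisubstituted epoxide and the isolated alkenes are inert and the alkene geometry is kept.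

Step 16
Reactants: 22 (2Z)-2-[(2R,3S,4S)-2-{3-[(tert-butyldimethylsilyl)oxy]propyl}-4-hydroxy-3,4-dimethyl-3-{(3E)-4-methyl-6-[(2R,3S)-3-methyl-3-(4-methylpent-3-en-1-yl)oxiran-2-yl]hex-3-en-1-yl}cyclohexylidene]propan-1-ol
Product: 23 (2Z)-2-[(2R,3S,4S)-4-hydroxy-2-(3-hydroxypropyl)-3,4-dimethyl-3-{(3E)-4-methyl-6-[(2R,3S)-3-methyl-3-(4-methylpent-3-en-1-yl)oxiran-2-yl]hex-3-en-1-yl}cyclohexylidene]propan-1-ol
Conditions: Bu4NF, AcOH, THF, 0 °C → rt
Reagents that add atoms: none
Why: Fluoride cleavage of the primary silyl ether, buffered with acetic acid so that the epoxide and the allylic alcohol are not disturbed.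

Step 17
Reactants: 23 (2Z)-2-[(2R,3S,4S)-4-hydroxy-2-(3-hydroxypropyl)-3,4-dimethyl-3-{(3E)-4-methyl-6-[(2R,3S)-3-methyl-3-(4-methylpent-3-en-1-yl)oxiran-2-yl]hex-3-en-1-yl}cyclohexylidene]propan-1-ol
Product: 24 (2Z)-2-[(2R,3S,4S)-4-hydroxy-2-(3-hydroxypropyl)-3,4-dimethyl-3-{(3E)-4-methyl-6-[(2R,3S)-3-methyl-3-(4-methylpent-3-en-1-yl)oxiran-2-yl]hex-3-en-1-yl}cyclohexylidene]propanal (target)
Conditions: MnO2 (activated, excess), CH2Cl2, rt
Reagents that add atoms: none
Why: Chemoselective oxidation of the allylic alcohol by manganese dioxide, which should leave the saturated primary and the tertiary hydroxyl alone and, being neutral, preserve the epoxide and the (Z)-enal geometry.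

**Compound list**

1 | 5-[(tert-butyldimethylsilyl)oxy]pentanoic acid | OC(=O)CCCCO[Si](C)(C)C(C)(C)C | starting material
2 | (2Z)-3-methylpent-2-en-4-yn-1-ol | C#C/C(C)=C\CO | starting material
3 | (2Z)-3-methylpent-2-en-4-yn-1-yl 5-[(tert-butyldimethylsilyl)oxy]pentanoate | C#C/C(C)=C\COC(=O)CCCCO[Si](C)(C)C(C)(C)C | intermediate
4 | boron ketene acetal of 3 (O-diazaborolidinyl, (S,S)-ligand, alkyl chain cis to O–B) | C#C/C(C)=C\CO/C(OB1N(S(=O)(=O)c2cc(cc(c2)C(F)(F)F)C(F)(F)F)[C@@H](c2ccccc2)[C@H](c2ccccc2)N1S(=O)(=O)c1cc(cc(c1)C(F)(F)F)C(F)(F)F)=C/CCCO[Si](C)(C)C(C)(C)C | intermediate (not isolated)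
5 | (2S,3S)-2-{3-[(tert-butyldimethylsilyl)oxy]propyl}-3-ethynyl-3-methylpent-4-enoic acid | C=C[C@@](C#C)(C)[C@H](CCCO[Si](C)(C)C(C)(C)C)C(=O)O | intermediate
6 | (3S,4S)-3-{3-[(tert-butyldimethylsilyl)oxy]propyl}-4-ethenyl-4-methyl-5-methylideneoxolan-2-one | C=C1OC(=O)[C@@H](CCCO[Si](C)(C)C(C)(C)C)[C@]1(C)C=C | intermediate
7 | methyl (4S,5S)-4-{3-[(tert-butyldimethylsilyl)oxy]propyl}-5-ethenyl-2,5-dimethyl-3,6-dioxoheptanoate (C2 epimers) | CC(=O)[C@@](C)(C=C)[C@H](CCCO[Si](C)(C)C(C)(C)C)C(=O)C(C)C(=O)OC | intermediate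
8 | methyl (2E,4S,5S)-4-{3-[(tert-butyldimethylsilyl)oxy]propyl}-5-ethenyl-2,5-dimethyl-3-{[(4-methylphenyl)sulfonyl]oxy}-6-oxohept-2-enoate | CC(=O)[C@@](C)(C=C)[C@H](CCCO[Si](C)(C)C(C)(C)C)/C(OS(=O)(=O)c1ccc(C)cc1)=C(/C)C(=O)OC | intermediate
9 | methyl (2Z,4R,5S)-4-{3-[(tert-butyldimethylsilyl)oxy]propyl}-5-ethenyl-2,3,5-trimethyl-6-oxohept-2-enoate | CC(=O)[C@@](C)(C=C)[C@H](CCCO[Si](C)(C)C(C)(C)C)/C(C)=C(/C)C(=O)OC | intermediate
10 | dilithium bis-enolate of 9 (ketone enolate at the acetyl group, ester dienolate with terminal CH2 from the 3-methyl) | [Li]OC(=C)[C@@](C)(C=C)[C@H](CCCO[Si](C)(C)C(C)(C)C)C(=C)C(C)=C(OC)O[Li] | intermediate (not isolated)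
11 | methyl (2Z)-2-[(2R,3S)-2-{3-[(tert-butyldimethylsilyl)oxy]propyl}-3-ethenyl-3-methyl-4-oxocyclohexylidene]propanoate | O=C1CC/C(=C(\C)C(=O)OC)[C@@H](CCCO[Si](C)(C)C(C)(C)C)[C@]1(C)C=C | intermediate
12 | methyl (2Z)-2-[(2R,3S,4S)-2-{3-[(tert-butyldimethylsilyl)oxy]propyl}-3-ethenyl-4-hydroxy-3,4-dimethylcyclohexylidene]propanoate | C[C@]1(O)CC/C(=C(\C)C(=O)OC)[C@@H](CCCO[Si](C)(C)C(C)(C)C)[C@]1(C)C=C | intermediate
13 | nerol, (2Z)-3,7-dimethylocta-2,6-dien-1-ol | CC(C)=CCC/C(C)=C\CO | starting material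
14 | [(2R,3S)-3-methyl-3-(4-methylpent-3-en-1-yl)oxiran-2-yl]methanol | OC[C@H]1O[C@@]1(C)CCC=C(C)C | intermediate
15 | [(2R,3S)-3-methyl-3-(4-methylpent-3-en-1-yl)oxiran-2-yl]methyl trifluoromethanesulfonate | FC(F)(F)S(=O)(=O)OC[C@H]1O[C@@]1(C)CCC=C(C)C | intermediate
16 | trimethyl{4-[(2R,3S)-3-methyl-3-(4-methylpent-3-en-1-yl)oxiran-2-yl]but-1-yn-1-yl}silane | C[Si](C)(C)C#CCC[C@H]1O[C@@]1(C)CCC=C(C)C | intermediate (not isolated)
17 | (2S,3R)-3-(but-3-yn-1-yl)-2-methyl-2-(4-methylpent-3-en-1-yl)oxirane | C#CCC[C@H]1O[C@@]1(C)CCC=C(C)C | intermediate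
18 | 4,4,5,5-tetramethyl-2-{(1E)-2-methyl-4-[(2R,3S)-3-methyl-3-(4-methylpent-3-en-1-yl)oxiran-2-yl]but-1-en-1-yl}-1,3,2-dioxaborolane | CC1(C)OB(/C=C(\C)CC[C@H]2O[C@@]2(C)CCC=C(C)C)OC1(C)C | intermediate
19 | (2S,3R)-3-[(3E)-4-iodo-3-methylbut-3-en-1-yl]-2-methyl-2-(4-methylpent-3-en-1-yl)oxirane | I/C=C(\C)CC[C@H]1O[C@@]1(C)CCC=C(C)C | intermediate
20 | B-alkyl-9-borabicyclo[3.3.1]nonane from 12 (vinyl group converted to CH2CH2–B) | C[C@]1(O)CC/C(=C(\C)C(=O)OC)[C@@H](CCCO[Si](C)(C)C(C)(C)C)[C@]1(C)CCB1C2CCCC1CCC2 | intermediate (not isolated)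
21 | methyl (2Z)-2-[(2R,3S,4S)-2-{3-[(tert-butyldimethylsilyl)oxy]propyl}-4-hydroxy-3,4-dimethyl-3-{(3E)-4-methyl-6-[(2R,3S)-3-methyl-3-(4-methylpent-3-en-1-yl)oxiran-2-yl]hex-3-en-1-yl}cyclohexylidene]propanoate | C[C@]1(O)CC/C(=C(\C)C(=O)OC)[C@@H](CCCO[Si](C)(C)C(C)(C)C)[C@]1(C)CC/C=C(\C)CC[C@H]2O[C@@]2(C)CCC=C(C)C | intermediate
22 | (2Z)-2-[(2R,3S,4S)-2-{3-[(tert-butyldimethylsilyl)oxy]propyl}-4-hydroxy-3,4-dimethyl-3-{(3E)-4-methyl-6-[(2R,3S)-3-methyl-3-(4-methylpent-3-en-1-yl)oxiran-2-yl]hex-3-en-1-yl}cyclohexylidene]propan-1-ol | C[C@]1(O)CC/C(=C(\C)CO)[C@@H](CCCO[Si](C)(C)C(C)(C)C)[C@]1(C)CC/C=C(\C)CC[C@H]2O[C@@]2(C)CCC=C(C)C | intermediate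
23 | (2Z)-2-[(2R,3S,4S)-4-hydroxy-2-(3-hydroxypropyl)-3,4-dimethyl-3-{(3E)-4-methyl-6-[(2R,3S)-3-methyl-3-(4-methylpent-3-en-1-yl)oxiran-2-yl]hex-3-en-1-yl}cyclohexylidene]propan-1-ol | C[C@]1(O)CC/C(=C(\C)CO)[C@@H](CCCO)[C@]1(C)CC/C=C(\C)CC[C@H]2O[C@@]2(C)CCC=C(C)C | intermediate
24 | (2Z)-2-[(2R,3S,4S)-4-hydroxy-2-(3-hydroxypropyl)-3,4-dimethyl-3-{(3E)-4-methyl-6-[(2R,3S)-3-methyl-3-(4-methylpent-3-en-1-yl)oxiran-2-yl]hex-3-en-1-yl}cyclohexylidene]propanal | CC(C)=CCC[C@]1(C)O[C@@H]1CC/C(C)=C/CC[C@@]1(C)[C@H](CCCO)/C(=C(/C)C=O)CC[C@]1(C)O | target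

**Step count**

Total: 17 steps. Longest linear sequence: 12 steps (steps 1–8 and 14–17); the epoxide half takes 5 steps (9–13) before the union.

**Steps most likely to fail**

Step 7 (proposed new method). The oxidation may couple through the α-carbon of the dienolate, the dienolate may rotate about its central bond before bond formation and lose the alkene geometry, the second deprotonation may stay incomplete, or intermolecular coupling may compete. The fallback uses known chemistry and sets out from 8. A Stille coupling with (tributylstannyl)methanol (palladium diacetate, XPhos, CsF, dioxane, 80 °C) should replace the tosylate with retention and give the hydroxymethyl enoate F1, in which CH2OH is cis to the 2-methyl and cannot lactonise. CBr4/PPh3 converts it into the allylic bromide F2. LiN(SiMe3)2 in THF at −78 °C then forms the lithium enolate F3 at the acetyl methyl, which closes the same ring bond by SN2 displacement of the allylic bromide (6-(enolendo)-exo-tet) without touching the alkene. The fallback comes back to the route at 11.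

Step 2. Face selection or chair/boat discrimination may be poor when the new bond is made to a fully substituted alkene carbon, and the Lewis-acidic boron bromide may add across the terminal alkyne before enolisation. The fallback sets out from 3 and replaces reagent control by resolution. LiN(i-Pr)2 (2.2 equiv) and Me3SiCl in THF–DMPU at −78 °C give the C,O-bis(trimethylsilyl) ketene acetal F4 (chain cis to OSi, acetylenic carbon silylated as well). Warming to rt gives the silyl ester F5 through the same chair arrangement. K2CO3 in methanol removes both silyl groups and gives the racemic acid F6. Crystallisation with (S)-1-phenylethylamine separates the salt F7 of 5 from the salt F8 of its enantiomer (the (R)-amine is used if F8 proves the less soluble salt), and dilute HCl liberates the acid. The fallback comes back to the route at 5.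

Step 8. Axial attack may compete, so that the methyl addition loses facial selectivity, or the hindered ketone may be enolised instead of attacked. The fallback sets out from 11 and puts the new carbon in the equatorial position under thermodynamic control. A Corey–Chaykovsky reaction with dimethylsulfoxonium methylide (Me3S(O)I, NaH, DMSO, rt) adds reversibly and should give the spiro-epoxide F9 with the new C–C bond equatorial and the oxygen axial. LiAlH4 in THF at 0 °C opens the epoxide at its CH2 carbon and reduces the ester in the same operation, giving the diol F10. Hydroboration with 9-BBN gives the alkylborane F11, which is coupled with 19 under the conditions of step 14. The fallback comes back to the route at 22.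

**Further compounds**

F1 | step 7 | methyl (2E)-4-{3-[(tert-butyldimethylsilyl)oxy]propyl}-5-ethenyl-3-(hydroxymethyl)-2,5-dimethyl-6-oxohept-2-enoate (stereocentres as in 9; CH2OH cis to the 2-methyl) | CC(=O)[C@@](C)(C=C)[C@H](CCCO[Si](C)(C)C(C)(C)C)/C(CO)=C(/C)C(=O)OC
F2 | step 7 | methyl (2E)-3-(bromomethyl)-4-{3-[(tert-butyldimethylsilyl)oxy]propyl}-5-ethenyl-2,5-dimethyl-6-oxohept-2-enoate (stereocentres as in 9) | CC(=O)[C@@](C)(C=C)[C@H](CCCO[Si](C)(C)C(C)(C)C)/C(CBr)=C(/C)C(=O)OC
F3 | step 7 | lithium enolate of F2 at the acetyl methyl (formed in the flask) | [Li]OC(=C)[C@@](C)(C=C)[C@H](CCCO[Si](C)(C)C(C)(C)C)/C(CBr)=C(/C)C(=O)OC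
F4 | step 2 | C,O-bis(trimethylsilyl) ketene acetal of 3 (alkyl chain cis to OSi; formed in the flask) | C[Si](C)(C)C#C/C(C)=C\CO/C(O[Si](C)(C)C)=C/CCCO[Si](C)(C)C(C)(C)C
F5 | step 2 | racemic trimethylsilyl 2-{3-[(tert-butyldimethylsilyl)oxy]propyl}-3-methyl-3-[(trimethylsilyl)ethynyl]pent-4-enoate, (2S,3S) and (2R,3R) (formed in the flask) | C=C[C@@](C#C[Si](C)(C)C)(C)[C@H](CCCO[Si](C)(C)C(C)(C)C)C(=O)O[Si](C)(C)C.C=C[C@](C#C[Si](C)(C)C)(C)[C@@H](CCCO[Si](C)(C)C(C)(C)C)C(=O)O[Si](C)(C)C
F6 | step 2 | racemic 2-{3-[(tert-butyldimethylsilyl)oxy]propyl}-3-ethynyl-3-methylpent-4-enoic acid, (2S,3S) and (2R,3R) | C=C[C@@](C#C)(C)[C@H](CCCO[Si](C)(C)C(C)(C)C)C(=O)O.C=C[C@](C#C)(C)[C@@H](CCCO[Si](C)(C)C(C)(C)C)C(=O)O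
F7 | step 2 | (S)-1-phenylethylammonium salt of 5 | C=C[C@@](C#C)(C)[C@H](CCCO[Si](C)(C)C(C)(C)C)C(=O)[O-].C[C@H]([NH3+])c1ccccc1
F8 | step 2 | (S)-1-phenylethylammonium salt of the (2R,3R)-enantiomer of 5 | C=C[C@](C#C)(C)[C@@H](CCCO[Si](C)(C)C(C)(C)C)C(=O)[O-].C[C@H]([NH3+])c1ccccc1
F9 | step 8 | spiro-epoxide of 11: methyl (2Z)-2-[5-{3-[(tert-butyldimethylsilyl)oxy]propyl}-4-ethenyl-4-methyl-1-oxaspiro[2.5]octan-6-ylidene]propanoate (epoxide oxygen axial, cis to the silyloxypropyl chain) | C1O[C@]12CC/C(=C(\C)C(=O)OC)[C@@H](CCCO[Si](C)(C)C(C)(C)C)[C@]2(C)C=C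
F10 | step 8 | (2Z)-2-[(2R,3S,4S)-2-{3-[(tert-butyldimethylsilyl)oxy]propyl}-3-ethenyl-4-hydroxy-3,4-dimethylcyclohexylidene]propan-1-ol | C[C@]1(O)CC/C(=C(\C)CO)[C@@H](CCCO[Si](C)(C)C(C)(C)C)[C@]1(C)C=C
F11 | step 8 | B-alkyl-9-borabicyclo[3.3.1]nonane from F10 (formed in the flask) | C[C@]1(O)CC/C(=C(\C)CO)[C@@H](CCCO[Si](C)(C)C(C)(C)C)[C@]1(C)CCB1C2CCCC1CCC2
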